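**Retrosynthetic overview**
- Last operation: the oxolane (O4–C1, 5-exo epoxide opening) and the ten-membered carbocycle (C5=C6, intramolecular vinylogous aldol condensation of the butenolide onto a C5 aldehyde) are closed in one flask from an acyclic epoxy aldehyde.
- That precursor comes from a Stille carbonylative three-component union (C7–C8(=O)–C9) of an (E)-allyl chloride made from (S)-linalool (source of C4), CO and a 4-stannylbutenolide; C8 is set by CBS reduction, C1/C10 by Shi epoxidation, and the C5 aldehyde comes from the linalool vinyl group.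
- The butenolide (first ring) is made from but-2-yne-1,4-diol by IBr addition and carbonylative lactonisation.
- Ring order: butenolide first, then oxolane and carbocycle together at the end; the angelate and acetate are carried from mid-route.

Assumption: the SMILES is read literally, i.e. (1S,4S,8S,10R), 5E and a (Z)-angelate, which places C5 and C10 trans on the oxolane; germacrane numbering is used (C1/C4 oxolane carbons, C5=C6 enol-lactone alkene, C8 angelate carbon, C10 carbinol, C12 lactone C=O, C13 CH2OAc).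

**Route**

Step 1
Reactants: 1 (S)-(+)-linalool
Product: 2 (2E,6S)-2,6-dimethylocta-2,7-diene-1,6-diol
Conditions: SeO2 (0.3 equiv), t-BuOOH, salicylic acid (cat.), CH2Cl2, 0 °C → rt
Reagents that add atoms: tert-butyl hydroperoxide, CC(C)(C)OO
Why: Sharpless SeO2/t-BuOOH allylic oxidation (ene reaction then [2,3]-sigmatropic shift) attacks only the electron-rich trisubstituted alkene and oxidises its (E)-methyl group, which fixes the E geometry and leaves the carbinol stereocentre untouched.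

Step 2
Reactants: 2 (2E,6S)-2,6-dimethylocta-2,7-diene-1,6-diol
Product: 3 (3S,6E)-8-chloro-3,7-dimethylocta-1,6-dien-3-ol
Conditions: MsCl, LiCl, 2,4,6-collidine, DMF, 0 °C
Reagents that add atoms: lithium chloride, [Li+].[Cl-]
Why: Collington–Meyers chlorination (mesylate formed in situ, SN2 by chloride) converts only the primary allylic alcohol, without allylic transposition, while the hindered tertiary alcohol does not react.

Step 3
Reactants: 4 but-2-yne-1,4-diol
Product: 5 (E)-2-bromo-3-iodobut-2-ene-1,4-diol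
Conditions: IBr, CH2Cl2/MeCN, −20 → 0 °C
Reagents that add atoms: iodine monobromide, BrI
Why: Electrophilic anti addition of IBr across the symmetrical alkyne gives the (E)-dihalide, in which each halogen is cis to the CH2OH group on the other alkene carbon.

Step 4
Reactants: 5 (E)-2-bromo-3-iodobut-2-ene-1,4-diol
Product: 6 4-bromo-3-(hydroxymethyl)furan-2(5H)-one
Conditions: PdCl2(PPh3)2 (3 mol %), CO (1 atm), K2CO3, THF, 40 °C
Reagents that add atoms: carbon monoxide, [C-]#[O+]
Why: Cowell–Stille cyclocarbonylation of a (Z)-γ-hydroxy vinyl halide: zerovalent palladium inserts into the weaker carbon–iodine bond, CO inserts, and the cis CH2OH captures the acylpalladium to give the butenolide with the carbon–bromine bond kept.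

Step 5
Reactants: 6 4-bromo-3-(hydroxymethyl)furan-2(5H)-one
Product: 8 [2-oxo-4-(tributylstannyl)-2,5-dihydrofuran-3-yl]methyl acetate, via stannyl alcohol 7 (not isolated)
Conditions: (Bu3Sn)2, Pd(PPh3)4 (5 mol %), PhMe, 90 °C; then Ac2O, pyridine, DMAP (cat.), 0 °C
Reagents that add atoms: hexabutylditin, CCCC[Sn](CCCC)(CCCC)[Sn](CCCC)(CCCC)CCCC; acetic anhydride, CC(=O)OC(C)=O
Why: Palladium-catalysed stannylation of the activated β-bromo enoate with the distannane (Stille-type oxidative addition, Sn–Sn transmetalation, reductive elimination) is run on the free alcohol so that no allylic acetate is exposed to the catalyst, and the primary alcohol is then acetylated.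

Step 6
Reactants: 3 (3S,6E)-8-chloro-3,7-dimethylocta-1,6-dien-3-ol; 8 [2-oxo-4-(tributylstannyl)-2,5-dihydrofuran-3-yl]methyl acetate
Product: 9 {4-[(3E,7S)-7-hydroxy-3,7-dimethylnona-3,8-dienoyl]-2-oxo-2,5-dihydrofuran-3-yl}methyl acetate
Conditions: Pd2(dba)3 (2.5 mol %), AsPh3 (10 mol %), CO (3 atm), THF, 50 °C
Reagents that add atoms: carbon monoxide, [C-]#[O+]
Why: Stille carbonylative coupling of an allyl chloride with a vinylstannane: the syn π-allylpalladium complex takes up CO at its unsubstituted terminus and the acylpalladium is transferred to the stannane, forming C8–C9 and C7–C8 with the E alkene retained.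

Step 7
Reactants: 9 {4-[(3E,7S)-7-hydroxy-3,7-dimethylnona-3,8-dienoyl]-2-oxo-2,5-dihydrofuran-3-yl}methyl acetate
Product: 10 {4-[(1S,3E,7S)-1,7-dihydroxy-3,7-dimethylnona-3,8-dien-1-yl]-2-oxo-2,5-dihydrofuran-3-yl}methyl acetate
Conditions: (R)-2-methyl-CBS-oxazaborolidine (0.3 equiv), catecholborane, PhMe, −78 °C
Reagents that add atoms: none
Why: Corey–Bakshi–Shibata reduction: the ketone binds with the large butenolide substituent away from the catalyst, so the (R)-catalyst delivers hydride to the face that gives (S)-C8 by reagent control, in a 1,2-sense and without touching the esters.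

Step 8
Reactants: 10 {4-[(1S,3E,7S)-1,7-dihydroxy-3,7-dimethylnona-3,8-dien-1-yl]-2-oxo-2,5-dihydrofuran-3-yl}methyl acetate; 11 angelic acid
Product: 13 (1S,3E,7S)-1-[4-(acetoxymethyl)-5-oxo-2,5-dihydrofuran-3-yl]-7-hydroxy-3,7-dimethylnona-3,8-dien-1-yl (2Z)-2-methylbut-2-enoate, via mixed anhydride 12 (not isolated)
Conditions: 11, 2,4,6-Cl3C6H2COCl, Et3N, PhMe, rt; then 10, PhMe, 75 °C
Reagents that add atoms: none
Why: Yamaguchi-type esterification through the angelic 2,4,6-trichlorobenzoic mixed anhydride acylates only the secondary alcohol and is the established way to install an angelate without Z-to-E isomerisation.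

Step 9
Reactants: 13 (1S,3E,7S)-1-[4-(acetoxymethyl)-5-oxo-2,5-dihydrofuran-3-yl]-7-hydroxy-3,7-dimethylnona-3,8-dien-1-yl (2Z)-2-methylbut-2-enoate
Product: 14 7-O-trimethylsilyl ether of 13
Conditions: N-(trimethylsilyl)imidazole, CH2Cl2, 40 °C
Reagents that add atoms: N-(trimethylsilyl)imidazole, C[Si](C)(C)n1ccnc1
Why: Neutral silyl transfer masks the tertiary alcohol so that it can neither open the epoxide prematurely nor expose an α-hydroxy aldehyde to periodate in step 11.

Step 10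
Reactants: 14 7-O-trimethylsilyl ether of 13
Product: 15 (1S)-1-[4-(acetoxymethyl)-5-oxo-2,5-dihydrofuran-3-yl]-2-{(2R,3R)-2-methyl-3-[(3S)-3-methyl-3-(trimethylsilyloxy)pent-4-en-1-yl]oxiran-2-yl}ethyl (2Z)-2-methylbut-2-enoate
Conditions: Shi ketone (1,2:4,5-di-O-isopropylidene-D-erythro-2,3-hexodiulo-2,6-pyranose, from D-fructose, 0.3 equiv), KHSO5 (as 2KHSO5·KHSO4·K2SO4), K2CO3, Bu4NHSO4, MeCN/CH2(OMe)2/aq. Na2B4O7 buffer, 0 °C
Reagents that add atoms: potassium peroxymonosulfate, [K+].[O-]S(=O)(=O)OO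
Why: Shi asymmetric epoxidation (chiral dioxirane, spiro transition state) attacks only the electron-rich trisubstituted alkene, and the D-fructose-derived ketone gives the (R,R)-epoxide, which sets C10 (R) and prepares C1 for inversion.

Step 11
Reactants: 15 (1S)-1-[4-(acetoxymethyl)-5-oxo-2,5-dihydrofuran-3-yl]-2-{(2R,3R)-2-methyl-3-[(3S)-3-methyl-3-(trimethylsilyloxy)pent-4-en-1-yl]oxiran-2-yl}ethyl (2Z)-2-methylbut-2-enoate
Product: 17 (1S)-1-[4-(acetoxymethyl)-5-oxo-2,5-dihydrofuran-3-yl]-2-{(2R,3R)-2-methyl-3-[(3S)-3-methyl-4-oxo-3-(trimethylsilyloxy)butyl]oxiran-2-yl}ethyl (2Z)-2-methylbut-2-enoate, via vicinal diol 16 (not isolated)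
Conditions: OsO4 (2 mol %), NMO, acetone/H2O, rt; then NaIO4, THF/pH 7 buffer, 0 °C
Reagents that add atoms: N-methylmorpholine N-oxide, C[N+]1([O-])CCOCC1; water, O
Why: Upjohn dihydroxylation takes the monosubstituted vinyl group in preference to the electron-poor angelate and butenolide alkenes, and periodate glycol cleavage then gives the non-enolisable α-silyloxy aldehyde, which the silyl ether protects from further cleavage.

Step 12
Reactants: 17 (1S)-1-[4-(acetoxymethyl)-5-oxo-2,5-dihydrofuran-3-yl]-2-{(2R,3R)-2-methyl-3-[(3S)-3-methyl-4-oxo-3-(trimethylsilyloxy)butyl]oxiran-2-yl}ethyl (2Z)-2-methylbut-2-enoate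
Product: 22 CNP0162854.1 (1S,4S,8S,10R)-13-acetoxy-8-angeloyloxy-1,4-epoxy-10-hydroxygermacra-5E,7(11)-dien-6,12-olide, via oxolane aldehyde 18 (not isolated), via silyloxyfuran aldehyde 19 (not isolated), via silyl aldol macrocycle 20 (not isolated), via O-silyl target 21 (not isolated)
Conditions: CSA (0.2 equiv), wet CH2Cl2, 0 °C; then iPr2NEt, TMSOTf, CH2Cl2 (2 mM), −78 → 0 °C; then DBU, rt; 1 M HCl/THF work-up
Reagents that add atoms: none
Why: Proposed new method: acid removes the labile tertiary silyl group and O-4 opens the protonated epoxide 5-exo at C1 with inversion (as in furanoid linalool oxide formation) to give the 2,5-trans oxolane with C1 (S) and C10 (R), after which, in the same flask, the butenolide is converted into its 2-silyloxyfuran, which adds through C6 to the C5 aldehyde (intramolecular vinylogous Mukaiyama aldol) and loses silanolate under DBU (E1cB) to give the ring-enforced 5E enol lactone; the closest known chemistry is the one-pot silyl triflate/amine then DBU condensation of butenolides with aldehydes (Boukouvalas), here run intramolecularly to close a ten-membered ring.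

**Compound list**
1 | (S)-(+)-linalool, (3S)-3,7-dimethylocta-1,6-dien-3-ol | C=C[C@@](C)(O)CCC=C(C)C | starting material
2 | (2E,6S)-2,6-dimethylocta-2,7-diene-1,6-diol | C=C[C@@](C)(O)CC/C=C(\C)CO | intermediate
3 | (3S,6E)-8-chloro-3,7-dimethylocta-1,6-dien-3-ol | C=C[C@@](C)(O)CC/C=C(\C)CCl | intermediate
4 | but-2-yne-1,4-diol | OCC#CCO | starting material
5 | (E)-2-bromo-3-iodobut-2-ene-1,4-diol | OC/C(Br)=C(\I)CO | intermediate
6 | 4-bromo-3-(hydroxymethyl)furan-2(5H)-one | O=C1OCC(Br)=C1CO | intermediate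
7 | 3-(hydroxymethyl)-4-(tributylstannyl)furan-2(5H)-one (not isolated) | O=C1OCC([Sn](CCCC)(CCCC)CCCC)=C1CO | intermediate
8 | [2-oxo-4-(tributylstannyl)-2,5-dihydrofuran-3-yl]methyl acetate | CC(=O)OCC1=C([Sn](CCCC)(CCCC)CCCC)COC1=O | intermediate
9 | {4-[(3E,7S)-7-hydroxy-3,7-dimethylnona-3,8-dienoyl]-2-oxo-2,5-dihydrofuran-3-yl}methyl acetate | C=C[C@@](C)(O)CC/C=C(\C)CC(=O)C1=C(COC(C)=O)C(=O)OC1 | intermediate
10 | {4-[(1S,3E,7S)-1,7-dihydroxy-3,7-dimethylnona-3,8-dien-1-yl]-2-oxo-2,5-dihydrofuran-3-yl}methyl acetate | C=C[C@@](C)(O)CC/C=C(\C)C[C@H](O)C1=C(COC(C)=O)C(=O)OC1 | intermediate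
11 | angelic acid, (2Z)-2-methylbut-2-enoic acid | C/C=C(/C)C(=O)O | starting material
12 | (2Z)-2-methylbut-2-enoic 2,4,6-trichlorobenzoic anhydride (not isolated) | C/C=C(/C)C(=O)OC(=O)c1c(Cl)cc(Cl)cc1Cl | intermediate
13 | (1S,3E,7S)-1-[4-(acetoxymethyl)-5-oxo-2,5-dihydrofuran-3-yl]-7-hydroxy-3,7-dimethylnona-3,8-dien-1-yl (2Z)-2-methylbut-2-enoate | C=C[C@@](C)(O)CC/C=C(\C)C[C@H](OC(=O)/C(C)=C\C)C1=C(COC(C)=O)C(=O)OC1 | intermediate
14 | (1S,3E,7S)-1-[4-(acetoxymethyl)-5-oxo-2,5-dihydrofuran-3-yl]-3,7-dimethyl-7-(trimethylsilyloxy)nona-3,8-dien-1-yl (2Z)-2-methylbut-2-enoate | C=C[C@@](C)(O[Si](C)(C)C)CC/C=C(\C)C[C@H](OC(=O)/C(C)=C\C)C1=C(COC(C)=O)C(=O)OC1 | intermediate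
15 | (1S)-1-[4-(acetoxymethyl)-5-oxo-2,5-dihydrofuran-3-yl]-2-{(2R,3R)-2-methyl-3-[(3S)-3-methyl-3-(trimethylsilyloxy)pent-4-en-1-yl]oxiran-2-yl}ethyl (2Z)-2-methylbut-2-enoate | C=C[C@@](C)(O[Si](C)(C)C)CC[C@H]1O[C@]1(C)C[C@H](OC(=O)/C(C)=C\C)C2=C(COC(C)=O)C(=O)OC2 | intermediate
16 | 4,5-dihydroxy analogue of 15 (vinyl group converted to CH(OH)CH2OH, C4' epimers; not isolated) | OCC(O)[C@@](C)(O[Si](C)(C)C)CC[C@H]1O[C@]1(C)C[C@H](OC(=O)/C(C)=C\C)C2=C(COC(C)=O)C(=O)OC2 | intermediate
17 | (1S)-1-[4-(acetoxymethyl)-5-oxo-2,5-dihydrofuran-3-yl]-2-{(2R,3R)-2-methyl-3-[(3S)-3-methyl-4-oxo-3-(trimethylsilyloxy)butyl]oxiran-2-yl}ethyl (2Z)-2-methylbut-2-enoate | O=C[C@@](C)(O[Si](C)(C)C)CC[C@H]1O[C@]1(C)C[C@H](OC(=O)/C(C)=C\C)C2=C(COC(C)=O)C(=O)OC2 | intermediate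
18 | (1S,3R)-1-[4-(acetoxymethyl)-5-oxo-2,5-dihydrofuran-3-yl]-3-[(2S,5S)-5-formyl-5-methyloxolan-2-yl]-3-hydroxybutyl (2Z)-2-methylbut-2-enoate (not isolated) | C/C=C(/C)C(=O)O[C@@H](C[C@@](C)(O)[C@@H]1CC[C@@](C)(C=O)O1)C2=C(COC(C)=O)C(=O)OC2 | intermediate
19 | (1S,3R)-1-[4-(acetoxymethyl)-5-(trimethylsilyloxy)furan-3-yl]-3-[(2S,5S)-5-formyl-5-methyloxolan-2-yl]-3-(trimethylsilyloxy)butyl (2Z)-2-methylbut-2-enoate (not isolated) | C/C=C(/C)C(=O)O[C@@H](C[C@@](C)(O[Si](C)(C)C)[C@@H]1CC[C@@](C)(C=O)O1)c2coc(O[Si](C)(C)C)c2COC(C)=O | intermediate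
20 | (1S,4S,8S,10R)-13-acetoxy-8-angeloyloxy-1,4-epoxy-5,10-bis(trimethylsilyloxy)germacr-7(11)-en-6,12-olide (C5/C6 epimers; not isolated) | C/C=C(/C)C(=O)O[C@H]1C[C@@](C)(O[Si](C)(C)C)[C@@H]2CC[C@@](C)(C(O[Si](C)(C)C)C3OC(=O)C(COC(C)=O)=C31)O2 | intermediate
21 | (1S,4S,8S,10R)-13-acetoxy-8-angeloyloxy-1,4-epoxy-10-(trimethylsilyloxy)germacra-5E,7(11)-dien-6,12-olide (not isolated) | C/C=C(/C)C(=O)O[C@H]1C[C@@](C)(O[Si](C)(C)C)[C@@H]2CC[C@@](C)(/C=C3/OC(=O)C(COC(C)=O)=C31)O2 | intermediate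
22 | CNP0162854.1, (1S,4S,8S,10R)-13-acetoxy-8-angeloyloxy-1,4-epoxy-10-hydroxygermacra-5E,7(11)-dien-6,12-olide | C/C=C(/C)C(=O)O[C@H]1C[C@@](C)(O)[C@@H]2CC[C@@](C)(/C=C3/OC(=O)C(COC(C)=O)=C31)O2 | target

**Step count and risks**

Total step count: 12. Longest linear sequence: 10 steps (from 4 through steps 3 to 12); the linalool branch is 9 steps.

Most likely to fail:

1. Step 12. The carbon–carbon bond-forming closure has to build a ten-membered ring onto a 2,5-trans-bridged oxolane, which may be too strained. The acid-mediated oxolane closure can also give some 6-endo product, and the silyloxyfuran or dienolate can lose the C13 acetate. Fallback (sets out from 17, comes back at 22): reverse the order of ring formation. 17 is treated directly with iPr2NEt/TMSOTf at high dilution, which gives the silyloxyfuran epoxy aldehyde F1 and, by vinylogous Mukaiyama aldol closure of the still monocyclic ten-membered ring, the epoxy silyl aldol macrocycle F2. DBU then eliminates silanolate to give the epoxy dienolide F3, in which the oxolane is not yet formed. CSA in wet CH2Cl2 finally removes the tertiary silyl group and lets O-4 open the epoxide transannularly at C1, giving 22.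

2. Step 6. Transmetalation from the electron-poor stannane may be slow, which would allow direct allyl–vinyl coupling or migration of the C1=C10 alkene into conjugation with the new ketone. Fallback (sets out from 3 and 8, comes back at 9): build the C7–C8 bond by carbonyl addition instead. 3 is formylated (Pd(PPh3)4, CO, Bu3SnH) to the β,γ-unsaturated aldehyde F4, and 8 is converted with I2 into the iodobutenolide F5. Nozaki–Hiyama–Kishi coupling of F4 with F5 (CrCl2, NiCl2 cat., DMF) gives the secondary alcohol F6 as a mixture of C8 epimers, and Dess–Martin periodinane oxidises F6 to 9, so that step 7 still sets C8.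

3. Step 11. The tertiary silyl ether may not survive the aqueous oxidation, and once it is lost periodate cleaves the C4–C5 bond of the resulting α-hydroxy aldehyde; OsO4 must also prefer the hindered vinyl group over the angelate. Fallback (sets out from 15, comes back at 18): give up the masked alcohol and close the oxolane first. CSA in wet CH2Cl2 turns 15 into the vinyl oxolane F7, whose ether oxygen cannot take part in glycol cleavage. OsO4/NMO then gives the diol F8 and NaIO4 gives 18, which is taken through the second and third stages of step 12.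

**Further compounds**
F1 | step 12 | (1S)-1-[4-(acetoxymethyl)-5-(trimethylsilyloxy)furan-3-yl]-2-{(2R,3R)-2-methyl-3-[(3S)-3-methyl-4-oxo-3-(trimethylsilyloxy)butyl]oxiran-2-yl}ethyl (2Z)-2-methylbut-2-enoate | O=C[C@@](C)(O[Si](C)(C)C)CC[C@H]1O[C@]1(C)C[C@H](OC(=O)/C(C)=C\C)c2coc(O[Si](C)(C)C)c2COC(C)=O
F2 | step 12 | (1R,4S,8S,10R)-13-acetoxy-8-angeloyloxy-1,10-epoxy-4,5-bis(trimethylsilyloxy)germacr-7(11)-en-6,12-olide (C5/C6 epimers) | C/C=C(/C)C(=O)O[C@H]1C[C@@]2(C)O[C@@H]2CC[C@](C)(O[Si](C)(C)C)C(O[Si](C)(C)C)C3OC(=O)C(COC(C)=O)=C31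
F3 | step 12 | (1R,4S,8S,10R)-13-acetoxy-8-angeloyloxy-1,10-epoxy-4-(trimethylsilyloxy)germacra-5E,7(11)-dien-6,12-olide | C/C=C(/C)C(=O)O[C@H]1C[C@@]2(C)O[C@@H]2CC[C@](C)(O[Si](C)(C)C)/C=C3/OC(=O)C(COC(C)=O)=C31
F4 | step 6 | (3E,7S)-7-hydroxy-3,7-dimethylnona-3,8-dienal | C=C[C@@](C)(O)CC/C=C(\C)CC=O
F5 | step 6 | (4-iodo-2-oxo-2,5-dihydrofuran-3-yl)methyl acetate | CC(=O)OCC1=C(I)COC1=O
F6 | step 6 | {4-[(1RS,3E,7S)-1,7-dihydroxy-3,7-dimethylnona-3,8-dien-1-yl]-2-oxo-2,5-dihydrofuran-3-yl}methyl acetate | C=C[C@@](C)(O)CC/C=C(\C)CC(O)C1=C(COC(C)=O)C(=O)OC1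
F7 | step 11 | (1S,3R)-1-[4-(acetoxymethyl)-5-oxo-2,5-dihydrofuran-3-yl]-3-[(2S,5S)-5-ethenyl-5-methyloxolan-2-yl]-3-hydroxybutyl (2Z)-2-methylbut-2-enoate | C/C=C(/C)C(=O)O[C@@H](C[C@@](C)(O)[C@@H]1CC[C@@](C)(C=C)O1)C2=C(COC(C)=O)C(=O)OC2
F8 | step 11 | (1S,3R)-1-[4-(acetoxymethyl)-5-oxo-2,5-dihydrofuran-3-yl]-3-[(2S,5S)-5-(1,2-dihydroxyethyl)-5-methyloxolan-2-yl]-3-hydroxybutyl (2Z)-2-methylbut-2-enoate | C/C=C(/C)C(=O)O[C@@H](C[C@@](C)(O)[C@@H]1CC[C@@](C)(C(O)CO)O1)C2=C(COC(C)=O)C(=O)OC2
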